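**Retrosynthetic overview**
1. Target 10 ⇒ isocaviunin 7: the C6–prenyl bond comes from an aromatic Claisen shift of the 7-O-(1,1-dimethylallyl) ether 9; C8 carries OMe, so only C6 can accept the group.
2. 7 ⇒ 4: key disconnection is the C5–OH bond (C–O), made by carbonyl-directed peri C–H borylation/oxidation of the 7-hydroxy-8-methoxyisoflavone 4.
3. 4 ⇒ 2-methoxyresorcinol 1 + arylacetic acid 2 + one carbon from DMF: acylation at C4 of 1, then formylative ring closure through the only ortho OH, which fixes OMe at C8.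
4. Ring order: rings A (from 1) and B (from 2) are bought; the pyranone ring C is the only ring formed (step 1); the C5 oxygen and then the C6 prenyl follow.

Assumption: the target has no stereocentre and its only non-ring alkene carries two identical methyl groups, so it is achiral and "single enantiomer" needs no action; 1, 2 and 8 are taken as catalogue chemicals.

**Step 1**
Reactants: 1 2-methoxybenzene-1,3-diol (2-methoxyresorcinol); 2 2,4,5-trimethoxyphenylacetic acid
Product: 4 7-hydroxy-8-methoxy-3-(2,4,5-trimethoxyphenyl)-4H-chromen-4-one, via deoxybenzoin 3 (not isolated)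
Conditions: BF3·OEt2 (neat), 85 °C, 2 h; then DMF, MsCl (3 equiv), 55→75 °C, 2 h; aq. NaOAc work-up
Reagents that add atoms: N,N-dimethylformamide, CN(C)C=O (gives C2–H of the pyranone)
Why: Friedel–Crafts acylation occurs at C4 of 1 (ortho to one OH, para to the other), then Vilsmeier-type formylation of the benzylic CH2 by the DMF/MsCl iminium salt and cyclisation through the single ortho OH give the isoflavone with OMe necessarily at C8; no stereocentre is formed.

**Step 2**
Reactants: 4 7-hydroxy-8-methoxy-3-(2,4,5-trimethoxyphenyl)-4H-chromen-4-one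
Product: 7 5,7-dihydroxy-8-methoxy-3-(2,4,5-trimethoxyphenyl)-4H-chromen-4-one (isocaviunin), via 7-O-Bpin isoflavone 5 (not isolated), via 5-Bpin-7-O-Bpin isoflavone 6 (not isolated)
Conditions: [Ir(OMe)(cod)]2 (2.5 mol%), P[3,5-(CF3)2C6H3]3 (10 mol%), B2pin2 (1.6 equiv), mesitylene, 100 °C, N2; then Me3NO (3 equiv), THF, rt; aq. NH4Cl
Reagents that add atoms: trimethylamine N-oxide, C[N+](C)(C)[O-] (gives the C5 oxygen); bis(pinacolato)diboron, CC1(C)OB(OC1(C)C)B1OC(C)(C)C(C)(C)O1 (boron carried only by 5 and 6)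
Why: Proposed new method: the 7-OH is O-borylated first (B2pin2 gives HBpin, which then serves as the C–H borylating agent with loss of H2), the Lewis-basic vinylogous-ester C4=O then binds the Ir(III) boryl centre, which the monodentate electron-poor phosphine leaves coordinatively unsaturated, so that C–H cleavage occurs only at the peri C5–H through a planar five-membered iridacycle (C6–H is shielded by the adjacent OBpin, the B-ring C–H bonds are flanked by OMe), and the C5–Bpin bond is turned into C5–O by 1,2-aryl shift in the Me3NO–boronate adduct under conditions that leave the electron-rich B ring and the enone untouched; the closest known reaction types are ketone- and ester-directed Ir-catalysed ortho C–H borylation of simple aryl ketones and benzoates, Ru(II)-catalysed C5–H hydroxylation of flavones with iodine(III) oxidants in TFA, and one-pot arene borylation/oxidation to phenols; no stereocentre is formed.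

**Step 3**
Reactants: 7 isocaviunin; 8 tert-butyl 2-methylbut-3-en-2-yl carbonate
Product: 10 5,7-dihydroxy-8-methoxy-6-(3-methylbut-2-en-1-yl)-3-(2,4,5-trimethoxyphenyl)-4H-chromen-4-one (6-prenylisocaviunin), via 7-O-(1,1-dimethylallyl) ether 9 (not isolated)
Conditions: Pd(PPh3)4 (5 mol%), THF, 4 Å MS, 0 °C→rt; silica plug, solvent switch; Eu(fod)3 (10 mol%), PhCl, 90 °C
Reagents that add atoms: none
Why: Tsuji–Trost O-allylation of the acidic, non-chelated 7-OH at the tertiary terminus of the π-prenyl-Pd complex gives the reverse-prenyl ether, whose aromatic Claisen [3,3] rearrangement can end only at C6 (C8 bears OMe, the para position is the ring fusion) and delivers the linear prenyl group after rearomatisation; no stereocentre is formed.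

**Compound list**
1 | 2-methoxybenzene-1,3-diol | COc1c(O)cccc1O | starting material
2 | 2,4,5-trimethoxyphenylacetic acid | COc1cc(OC)c(CC(=O)O)cc1OC | starting material
3 | 1-(2,4-dihydroxy-3-methoxyphenyl)-2-(2,4,5-trimethoxyphenyl)ethan-1-one | COc1cc(OC)c(CC(=O)c2ccc(O)c(OC)c2O)cc1OC | intermediate (not isolated)
4 | 7-hydroxy-8-methoxy-3-(2,4,5-trimethoxyphenyl)-4H-chromen-4-one | COc1cc(OC)c(-c2coc3c(OC)c(O)ccc3c2=O)cc1OC | intermediate
5 | 8-methoxy-7-[(4,4,5,5-tetramethyl-1,3,2-dioxaborolan-2-yl)oxy]-3-(2,4,5-trimethoxyphenyl)-4H-chromen-4-one | COc1cc(OC)c(-c2coc3c(OC)c(OB4OC(C)(C)C(C)(C)O4)ccc3c2=O)cc1OC | intermediate (not isolated)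
6 | 8-methoxy-5-(4,4,5,5-tetramethyl-1,3,2-dioxaborolan-2-yl)-7-[(4,4,5,5-tetramethyl-1,3,2-dioxaborolan-2-yl)oxy]-3-(2,4,5-trimethoxyphenyl)-4H-chromen-4-one | COc1cc(OC)c(-c2coc3c(OC)c(OB4OC(C)(C)C(C)(C)O4)cc(B4OC(C)(C)C(C)(C)O4)c3c2=O)cc1OC | intermediate (not isolated)
7 | 5,7-dihydroxy-8-methoxy-3-(2,4,5-trimethoxyphenyl)-4H-chromen-4-one (isocaviunin) | COc1cc(OC)c(-c2coc3c(OC)c(O)cc(O)c3c2=O)cc1OC | intermediate
8 | tert-butyl 2-methylbut-3-en-2-yl carbonate | CC(C)(C)OC(=O)OC(C)(C)C=C | starting material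
9 | 5-hydroxy-8-methoxy-7-[(2-methylbut-3-en-2-yl)oxy]-3-(2,4,5-trimethoxyphenyl)-4H-chromen-4-one | COc1cc(OC)c(-c2coc3c(OC)c(OC(C)(C)C=C)cc(O)c3c2=O)cc1OC | intermediate (not isolated)
10 | 5,7-dihydroxy-8-methoxy-6-(3-methylbut-2-en-1-yl)-3-(2,4,5-trimethoxyphenyl)-4H-chromen-4-one (6-prenylisocaviunin) | COc1cc(OC)c(-c2coc3c(OC)c(O)c(CC=C(C)C)c(O)c3c2=O)cc1OC | target

**Totals**
Total step count: 3. Longest linear sequence: 3 (1/2 → 4 → 7 → 10).

**Steps most likely to fail and fallbacks**

Step 2 (proposed new step; risks: borylation at C2–H or C6–H, Ir–H reduction of the enone, sluggish oxidation of the hindered peri boronate). The fallback uses known chemistry, sets out from 2 and comes back at 7, placing the A-ring oxygens the classical way. Acid 2 is condensed with phloroglucinol under the conditions of step 1; the deoxybenzoin 1-(2,4,6-trihydroxyphenyl)-2-(2,4,5-trimethoxyphenyl)ethan-1-one F1 closes in the same pot to 5,7-dihydroxy-3-(2,4,5-trimethoxyphenyl)-4H-chromen-4-one F2. Benzylation of the non-chelated 7-OH (BnBr, K2CO3, acetone) gives 7-benzyloxy-5-hydroxy-3-(2,4,5-trimethoxyphenyl)-4H-chromen-4-one F3. Elbs persulfate oxidation (K2S2O8, aq. KOH/pyridine, 0–20 °C) places oxygen para to the 5-OH as potassium 7-benzyloxy-5-hydroxy-4-oxo-3-(2,4,5-trimethoxyphenyl)-4H-chromen-8-yl sulfate F4, which is hydrolysed (dilute HCl, Na2SO3, 60 °C) to 7-benzyloxy-5,8-dihydroxy-3-(2,4,5-trimethoxyphenyl)-4H-chromen-4-one F5. Methylation of the non-chelated 8-OH (Me2SO4 1.05 equiv, K2CO3, acetone) gives 7-benzyloxy-5-hydroxy-8-methoxy-3-(2,4,5-trimethoxyphenyl)-4H-chromen-4-one F6, and hydrogenolysis (H2, Pd/C, EtOAc) returns to 7.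

Step 3 (risks: Pd-mediated isomerisation of 9 to the linear O-prenyl ether, loss of the tertiary allyl group, chroman formation from the product). The fallback sets out from 7 and comes back at 10 by cross-coupling instead of a sigmatropic shift. Iodination at the only free A-ring carbon (NIS 1.0 equiv, DMF, 0 °C) gives 5,7-dihydroxy-6-iodo-8-methoxy-3-(2,4,5-trimethoxyphenyl)-4H-chromen-4-one F7. Stille coupling with tributyl(3-methylbut-2-en-1-yl)stannane (Pd(PPh3)4, DMF, 90 °C) gives the linear prenyl arene 10.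

Step 1 (risks: side reactions of the electron-rich acid 2 in hot BF3·OEt2, over-formylation). The fallback sets out from 1 and comes back at 4 by a nitrile acylation and a separate ring closure. Houben–Hoesch reaction of 1 with 2,4,5-trimethoxyphenylacetonitrile (ZnCl2, HCl gas, Et2O, 0 °C) gives 1-(2,4-dihydroxy-3-methoxyphenyl)-2-(2,4,5-trimethoxyphenyl)ethan-1-iminium chloride F8. Hydrolysis in boiling water gives ketone 3, now isolated, which is closed with triethyl orthoformate (pyridine, cat. piperidine, reflux) to 4.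

**Further compounds**
F1 | step 2 | 1-(2,4,6-trihydroxyphenyl)-2-(2,4,5-trimethoxyphenyl)ethan-1-one | COc1cc(OC)c(CC(=O)c2c(O)cc(O)cc2O)cc1OC
F2 | step 2 | 5,7-dihydroxy-3-(2,4,5-trimethoxyphenyl)-4H-chromen-4-one | COc1cc(OC)c(-c2coc3cc(O)cc(O)c3c2=O)cc1OC
F3 | step 2 | 7-benzyloxy-5-hydroxy-3-(2,4,5-trimethoxyphenyl)-4H-chromen-4-one | COc1cc(OC)c(-c2coc3cc(OCc4ccccc4)cc(O)c3c2=O)cc1OC
F4 | step 2 | potassium 7-benzyloxy-5-hydroxy-4-oxo-3-(2,4,5-trimethoxyphenyl)-4H-chromen-8-yl sulfate | COc1cc(OC)c(-c2coc3c(OS(=O)(=O)[O-])c(OCc4ccccc4)cc(O)c3c2=O)cc1OC.[K+]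
F5 | step 2 | 7-benzyloxy-5,8-dihydroxy-3-(2,4,5-trimethoxyphenyl)-4H-chromen-4-one | COc1cc(OC)c(-c2coc3c(O)c(OCc4ccccc4)cc(O)c3c2=O)cc1OC
F6 | step 2 | 7-benzyloxy-5-hydroxy-8-methoxy-3-(2,4,5-trimethoxyphenyl)-4H-chromen-4-one | COc1cc(OC)c(-c2coc3c(OC)c(OCc4ccccc4)cc(O)c3c2=O)cc1OC
F7 | step 3 | 5,7-dihydroxy-6-iodo-8-methoxy-3-(2,4,5-trimethoxyphenyl)-4H-chromen-4-one | COc1cc(OC)c(-c2coc3c(OC)c(O)c(I)c(O)c3c2=O)cc1OC
F8 | step 1 | 1-(2,4-dihydroxy-3-methoxyphenyl)-2-(2,4,5-trimethoxyphenyl)ethan-1-iminium chloride | COc1cc(OC)c(CC(=[NH2+])c2ccc(O)c(OC)c2O)cc1OC.[Cl-]
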